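The runs stem from a simulated flask for substances that don't exist; noise was put on by code.

**Small charge.** I began from how small the free enzyme charge in this flask was, 0.02 mol% of the starting material, so the enzyme charged had to make on average 1000 turnovers to reach 20% conversion, while the impurity stood at 40.0% of the enzyme charge.

- spring: starting material 20 mM; second substrate 1 equiv; free enzyme 0.02 mol%; impurity 1.6 µM; the very flask that is asked about, followed so far
- flask: starting material 20 mM; second substrate 1.00 equiv; free enzyme 0.02 mol%; impurity 1.6 µM

spring run (percent of the starting material charged)

| time / h | target / % |
|---|---|
| 0.833 | 0.6 |
| 2.00 | 2.0 |
| 4.00 | 3.3 |
| 6.00 | 4.6 |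

(scatter of a reading: 0.3 percentage points)

1. apparent order in free enzyme when 20% of the starting material are converted (percent change of the rate of making target for one percent more free enzyme charged)
2. factor on the rate of making target when 20% of the starting material are converted if free enzyme is charged twice over

- no earlier run changes the charge of free enzyme; that part of a forecast is a guess

**Reading the rate.** In the spring run, target came at 0.0100 h⁻¹ of the charge up to 2.00 h, which was on average 100 turnovers, and then more slowly, at 0.00650 h⁻¹ up to 6.00 h. That reading of 0.650 for the ratio carries the scatter of 0.3 percentage points.

**Live share.** I took this slowing as one lasting factor, the live share (active catalyst fraction): the part of the enzyme charge still working once each impurity has taken one enzyme, 60.0%. The turnovers to 20% were ten times those of that early reading, so I expected the loss to be complete there, with the rate following enzyme charged minus impurity. I assumed that any slowing from conversion was a factor independent of the enzyme charge, so that it cancelled from both answers. My order was one over the live share, 1.67, and doubling gave 2.67, though the spring run never varied the enzyme, so this was a guess.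

**The forecast.** The forecast gave 1.6 and 2.6, a little below mine: “Because the runs never varied enzyme and binding may be partly reversible, I shade these slightly towards first order.”

**The result.** The simulation gave 1.7 and 2.67.

    free enzyme + impurity → spent catalyst (k = 7900 M⁻¹ s⁻¹)
    first complex → loaded enzyme + first product (k = 0.160 s⁻¹)
    second complex → free enzyme + target (k = 0.0310 s⁻¹)
    starting material + free enzyme ⇌ first complex (K = 230 M⁻¹, k = 270 M⁻¹ s⁻¹)
    second substrate + loaded enzyme ⇌ second complex (K = 130 M⁻¹, k = 19.0 M⁻¹ s⁻¹)

**One reason.** In this flask, impurity stood at 0% after 20.0 h and spent catalyst, the off-cycle form, held 40.0% of the catalyst charged, which left the live share I had reckoned. The run without the conversion of free enzyme and impurity into spent catalyst shows that step to be one reason: the order was 1.0 there against 1.7 in this flask, and the rate at 20% conversion was 1.67 times this flask's, which is one over the live share, 1.67.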